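* amount of complex with two exchanged at the end, in percent of the starting complex charged, for each flask in turn (midnight, autumn, summer)

common to all: starting complex 0.25 M
- Tuesday's: incoming ligand 0.18 M (in portions, 4); run made earlier; portions every 20 s
- Thursday's: incoming ligand 0.42 M (in portions, 4); run made earlier; portions every 20 s
- Monday's: incoming ligand 0.87 M (in portions, 4); run made earlier; portions every 20 s
- midnight: incoming ligand 0.200 M (in portions, 4); the portions of incoming ligand follow each other after 20 s, the first at the start; time 50 min
- autumn: incoming ligand 0.500 M (in portions, 4); the portions of incoming ligand follow each other after 20 s, the first at the start; time 50 min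
- summer: incoming ligand 0.750 M (in portions, 4); the portions of incoming ligand follow each other after 20 s, the first at the start; time 50 min

- Tuesday's (time / min: complex with two exchanged / %, complex with four exchanged / %): 3.00: 2.7, 0; 8.00: 10.0, 0; 15.0: 11.7, 1.4; 25.0: 15.3, 1.0
- Thursday's (time / min: complex with two exchanged / %, complex with four exchanged / %): 2.00: 4.0, 0; 5.00: 15.0, 0.9; 10.0: 17.4, 4.8; 25.0: 16.3, 7.0
- Monday's (time / min: complex with two exchanged / %, complex with four exchanged / %): 3.00: 15.7, 4.0; 8.00: 15.4, 21.5; 15.0: 8.5, 31.3; 25.0: 5.8, 31.7

(each reading ± 1 percentage point)



1. Start from the time of reading. The flasks are read at 50 min, but the runs stop at 25.0 min. Compare Thursday's last two readings of complex with two exchanged: they differ by 1.1 percentage points, against a scatter of 1 point. Take the last reading of each run as a first value for the end.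

2. Order the runs by the charge c(incoming ligand). The last reading goes from 15.3% on Tuesday to 16.3% on Thursday, then to 5.8% on Monday. Treat each new flask as its nearest run plus a small correction.

3. Compute the correction for midnight. The rise of the last reading from Tuesday to Thursday, as a share of the complex charged and divided by the difference in charge, is 0.0417 M⁻¹. Midnight lies 0.0200 M above Tuesday, so it gets 15.4%.

4. Define the drop as the fall of the last reading per M of charge beyond Thursday: 0.233 M⁻¹ of the complex charged. It gives autumn 14.4% and summer 8.60%.

5. Reforge the weak link, which is the first step's assumption at high charge. Monday's reading still fell by 2.7 points between 15.0 min and 25.0 min. Assume that a further half of that fall remains, a trim of 1.4 points, and commit to 7.25% for summer.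

The forecast gives 16%, 14% and 7.5%, its figures “trimmed slightly for the slow drift”. For summer it stands 0.25 points above my reckoning.

The flasks give 15.4%, 14.7% and 7.60%.

    complex with three exchanged + incoming ligand → leaving ligand + complex with four exchanged (k = 0.00840 M⁻¹ s⁻¹)
    complex with one exchanged + incoming ligand → leaving ligand + complex with two exchanged (k = 0.0330 M⁻¹ s⁻¹)
    complex with two exchanged + incoming ligand → leaving ligand + complex with three exchanged (k = 0.0160 M⁻¹ s⁻¹)
    starting complex + incoming ligand → leaving ligand + complex with one exchanged (k = 0.00490 M⁻¹ s⁻¹)
    complex with four exchanged ⇌ isomer of the product (K = 2.50, k = 0.00110 s⁻¹)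

Carry the drop from autumn's simulated value to summer, take off the trim, and it gives 7.52%. In autumn, complex with two exchanged has a half-life of 1.4 min by its onward step, reckoned with the whole charge present at once, short against the 50 min allowed. Yet incoming ligand, the limiting reagent, is down to 0.21% of its own charge at 50.0 min, and complex with two exchanged stands there at 14.7%.

Readings and results stem from a simulated flask from invented constants.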